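**Plan**
1. Numbering used throughout: lactone O–C2–C1–C15(=C17H2)–C16(=O); carbocycle C1–C2–C3=C4(Me)–C5–C6(OH)–C7=C8(Me)–C9–C10(OAc)–C11=C12(Me)–C13–C14(OAc)–C1.
2. Enabling feature: C2 is both the allylic carbinol carbon next to the (E)-C3=C4(Me) alkene of the 14-membered ring and the γ-carbon of the C16 acrylate ester. Joining a C3 alkenyl metal to a C2 aldehyde therefore closes the carbocycle and leaves an alkoxide five atoms from C16, which closes the butyrolactone.
3. Cuts, in order: O6–Si; C2–C3 together with O–C16 (macrolactone ⇒ open-chain iodo aldehyde ester 29); C1–C14 (⇒ aldehyde 24 + allyl bromide 4); C5–C6 and C9–C10 (propargyl units); the C–CH3 and C–CH2OH or C–I bonds made by alkyne carbometalation.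
4. Forward: the chain grows from C14 to C3 by three alkyne carboaluminations and two enal propargylations; a chromium allylation adds C1, C2 and C15–C17; the carbocycle is closed last at C2–C3 and the lactone forms in the same flask.
5. Stereochemistry: C10 and C6 from chiral phosphoric acid-controlled propargylation; C14 and C1 together from a ligand-controlled, syn-selective chromium allylation; C2 from the substrate (Felkin–Anh plus 1,3-anti) during ring closure; the three E-alkenes from syn-carbometalation.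

Key step: step 17

Remark: the handedness of (S)-TRIP is assigned by analogy with aryl and alkenyl aldehydes; the antipodal catalyst is used if a model run shows the opposite sense. The bis(oxazoline) ligand is used as the enantiomer that gives 26.
Abbreviations: TBS = tert-butyldimethylsilyl, TES = triethylsilyl, TBDPS = tert-butyldiphenylsilyl, TMS = trimethylsilyl, Bpin = pinacolatoboryl, TRIP = 3,3′-bis(2,4,6-triisopropylphenyl)-1,1′-binaphthyl-2,2′-diyl hydrogen phosphate.

**Route**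

Step 1
Reactants: 1 methyl acrylate; 2 2,2-dimethoxyacetaldehyde
Product: 3 methyl 3-hydroxy-4,4-dimethoxy-2-methylidenebutanoate (racemic)
Conditions: DABCO (0.5 equiv), 2 as 60% aq. solution, 1,4-dioxane/H2O, rt
Reagents that add atoms: none
Why: Morita–Baylis–Hillman reaction of an acrylate with a reactive, non-enolizable aldehyde; the racemic carbinol center is erased in step 2.

Step 2
Reactants: 3 methyl 3-hydroxy-4,4-dimethoxy-2-methylidenebutanoate
Product: 4 methyl (2Z)-2-(bromomethyl)-4,4-dimethoxybut-2-enoate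
Conditions: NBS, Me2S, CH2Cl2, 0 °C to rt
Reagents that add atoms: N-bromosuccinimide, O=C1CCC(=O)N1Br
Why: Allylic bromination of a Baylis–Hillman alcohol with transposition (SN2′ attack of bromide on the alkoxysulfonium salt) should give the thermodynamically preferred enoate with the acetal carbon cis to CH2Br, under neutral conditions that spare the acetal.

Step 3
Reactants: 5 4-[(tert-butyldimethylsilyl)oxy]but-1-yne
Product: 8 (2E)-5-(TBSO)-3-methylpent-2-en-1-ol, via alkenylalane 6 (not isolated), via lithium alanate 7 (not isolated)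
Conditions: Me3Al, Cp2ZrCl2 (0.25 equiv), CH2Cl2, 0 °C to rt; volatiles removed; n-BuLi, THF, −78 to 0 °C; (CH2O)n, rt; aq. work-up
Reagents that add atoms: trimethylaluminium, C[Al](C)C; formaldehyde (from paraformaldehyde), C=O
Why: Negishi carboalumination adds methyl and aluminium syn with aluminium on the terminal carbon, and hydroxymethylation of the alanate occurs with retention, which should fix the E geometry of the future C11=C12 alkene.

Step 4
Reactants: 8 (2E)-5-(TBSO)-3-methylpent-2-en-1-ol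
Product: 9 (2E)-5-(TBSO)-3-methylpent-2-enal
Conditions: MnO2, CH2Cl2, rt
Reagents that add atoms: none
Why: MnO2 oxidizes the allylic alcohol selectively to the enal without E/Z isomerization or over-oxidation.

Step 5
Reactants: 9 (2E)-5-(TBSO)-3-methylpent-2-enal; 10 allenylboronic acid pinacol ester
Product: 12 (4S,5E)-8-(TBSO)-6-methyloct-5-en-1-yn-4-ol, via boronate ester 11 (not isolated)
Conditions: (S)-TRIP (10 mol %), 4 Å MS, toluene, −20 °C; aq. NaHCO3 work-up
Reagents that add atoms: none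
Why: Chiral phosphoric acid-catalysed propargylation with an allenylboronate (SE2′ transfer through a six-membered chair transition state, the acid binding the boronate oxygen and the formyl hydrogen) should set the future C10 center as S under catalyst control; enals are established substrates.

Step 6
Reactants: 12 (4S,5E)-8-(TBSO)-6-methyloct-5-en-1-yn-4-ol
Product: 13 (4S,5E)-8-(TBSO)-6-methyl-4-(TESO)oct-5-en-1-yne
Conditions: TESCl, imidazole, DMF, 0 °C
Reagents that add atoms: chlorotriethylsilane, CC[Si](Cl)(CC)CC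
Why: Standard silylation; the TES group survives carboalumination and is later removed together with the primary TBS ether while the TBDPS ether stays.

Step 7
Reactants: 13 (4S,5E)-8-(TBSO)-6-methyl-4-(TESO)oct-5-en-1-yne
Product: 16 (2E,5S,6E)-9-(TBSO)-3,7-dimethyl-5-(TESO)nona-2,6-dien-1-ol, via alkenylalane 14 (not isolated), via lithium alanate 15 (not isolated)
Conditions: Me3Al, Cp2ZrCl2 (0.25 equiv), CH2Cl2, 0 °C to rt; volatiles removed; n-BuLi, THF, −78 to 0 °C; (CH2O)n, rt; aq. work-up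
Reagents that add atoms: trimethylaluminium, C[Al](C)C; formaldehyde (from paraformaldehyde), C=O
Why: Second Negishi carboalumination/hydroxymethylation as in step 3; silyl ethers and the trisubstituted alkene are inert and syn addition should fix the E geometry of the future C7=C8 alkene.

Step 8
Reactants: 16 (2E,5S,6E)-9-(TBSO)-3,7-dimethyl-5-(TESO)nona-2,6-dien-1-ol
Product: 17 (2E,5S,6E)-9-(TBSO)-3,7-dimethyl-5-(TESO)nona-2,6-dienal
Conditions: MnO2, CH2Cl2, rt
Reagents that add atoms: none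
Why: Chemoselective MnO2 oxidation of the primary allylic alcohol, as in step 4.

Step 9
Reactants: 17 (2E,5S,6E)-9-(TBSO)-3,7-dimethyl-5-(TESO)nona-2,6-dienal; 10 allenylboronic acid pinacol ester
Product: 19 (4S,5E,8S,9E)-12-(TBSO)-6,10-dimethyl-8-(TESO)dodeca-5,9-dien-1-yn-4-ol, via boronate ester 18 (not isolated)
Conditions: (S)-TRIP (10 mol %), 4 Å MS, toluene, −20 °C; aq. NaHCO3 work-up
Reagents that add atoms: none
Why: Second phosphoric acid-catalysed allenylboronate propargylation as in step 5; the catalyst should override the remote center and set the future C6 center as S.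

Step 10
Reactants: 19 (4S,5E,8S,9E)-12-(TBSO)-6,10-dimethyl-8-(TESO)dodeca-5,9-dien-1-yn-4-ol
Product: 20 (4S,5E,8S,9E)-12-(TBSO)-4-(TBDPSO)-6,10-dimethyl-8-(TESO)dodeca-5,9-dien-1-yne
Conditions: TBDPSCl, imidazole, DMF, rt
Reagents that add atoms: tert-butyl(chloro)diphenylsilane, CC(C)(C)[Si](Cl)(c1ccccc1)c1ccccc1
Why: Standard silylation with the acid-stable TBDPS group, which marks O6 as the one oxygen that stays unacetylated and should last until the final step.

Step 11
Reactants: 20 (4S,5E,8S,9E)-12-(TBSO)-4-(TBDPSO)-6,10-dimethyl-8-(TESO)dodeca-5,9-dien-1-yne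
Product: 22 (1E,4S,5E,8S,9E)-12-(TBSO)-4-(TBDPSO)-1-iodo-2,6,10-trimethyl-8-(TESO)dodeca-1,5,9-triene, via alkenylalane 21 (not isolated)
Conditions: Me3Al, Cp2ZrCl2 (0.25 equiv), CH2Cl2, 0 °C to rt; I2, THF, −30 to 0 °C
Reagents that add atoms: trimethylaluminium, C[Al](C)C; iodine, II
Why: Third Negishi carboalumination, quenched with iodine: syn addition and iododealumination with retention should give the (E)-1-iodo-2-methylalkene (future C3=C4) as a single isomer.

Step 12
Reactants: 22 (1E,4S,5E,8S,9E)-12-(TBSO)-4-(TBDPSO)-1-iodo-2,6,10-trimethyl-8-(TESO)dodeca-1,5,9-triene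
Product: 23 (3E,5S,7E,9S,11E)-9-(TBDPSO)-12-iodo-3,7,11-trimethyldodeca-3,7,11-triene-1,5-diol
Conditions: HF·pyridine, pyridine, THF, 0 °C to rt
Reagents that add atoms: none
Why: Selective desilylation: buffered HF·pyridine cleaves the primary TBS and the secondary TES ether much faster than the hindered secondary TBDPS ether, which should free O14 and O10 in one operation.

Step 13
Reactants: 23 (3E,5S,7E,9S,11E)-9-(TBDPSO)-12-iodo-3,7,11-trimethyldodeca-3,7,11-triene-1,5-diol
Product: 24 (3E,5S,7E,9S,11E)-9-(TBDPSO)-5-hydroxy-12-iodo-3,7,11-trimethyldodeca-3,7,11-trienal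
Conditions: TEMPO (10 mol %), PhI(OAc)2 (1.1 equiv), CH2Cl2, 0 °C to rt; used crude
Reagents that add atoms: none
Why: TEMPO/PhI(OAc)2 oxidation is strongly selective for primary over secondary alcohols and runs near neutrality, which should give the β,γ-unsaturated aldehyde without double-bond migration.

Step 14
Reactants: 24 (3E,5S,7E,9S,11E)-9-(TBDPSO)-5-hydroxy-12-iodo-3,7,11-trimethyldodeca-3,7,11-trienal; 4 methyl (2Z)-2-(bromomethyl)-4,4-dimethoxybut-2-enoate
Product: 26 methyl (3S,4S,6E,8S,10E,12S,14E)-12-(TBDPSO)-3-(dimethoxymethyl)-4,8-dihydroxy-15-iodo-6,10,14-trimethyl-2-methylidenepentadeca-6,10,14-trienoate, via bis(trimethylsilyl) ether 25 (not isolated)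
Conditions: 4 (1.5 equiv), CrCl2 (10 mol %), chiral carbazole-1,8-bis(oxazoline) ligand (12 mol %), Mn powder, TMSCl, i-Pr2NEt, THF, rt; then citric acid, MeOH, 0 °C
Reagents that add atoms: none
Why: Chromium-catalysed enantioselective 2-(alkoxycarbonyl)allylation (Nozaki–Hiyama-type allylation with manganese/TMSCl turnover): the allylchromium (trivalent) from 4 keeps the acetal carbon cis to CH2Cr and adds through its γ-carbon in a chair transition state, so O14 and C2 should emerge syn (3S,4S) while the ligand selects the aldehyde face; without nickel the alkenyl iodide is untouched, and silylation of the chromium alkoxide prevents lactonization of O14 onto C16.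

Step 15
Reactants: 26 methyl (3S,4S,6E,8S,10E,12S,14E)-12-(TBDPSO)-3-(dimethoxymethyl)-4,8-dihydroxy-15-iodo-6,10,14-trimethyl-2-methylidenepentadeca-6,10,14-trienoate
Product: 27 methyl (3S,4S,6E,8S,10E,12S,14E)-4,8-bis(acetyloxy)-12-(TBDPSO)-3-(dimethoxymethyl)-15-iodo-6,10,14-trimethyl-2-methylidenepentadeca-6,10,14-trienoate
Conditions: Ac2O, pyridine, DMAP (cat.), CH2Cl2, 0 °C
Reagents that add atoms: acetic anhydride, CC(=O)OC(C)=O
Why: DMAP-catalysed acetylation of both secondary alcohols installs the two acetates of the target and removes any chance of lactonization at O14.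

Step 16
Reactants: 27 methyl (3S,4S,6E,8S,10E,12S,14E)-4,8-bis(acetyloxy)-12-(TBDPSO)-3-(dimethoxymethyl)-15-iodo-6,10,14-trimethyl-2-methylidenepentadeca-6,10,14-trienoate
Product: 29 methyl (3S,4S,6E,8S,10E,12S,14E)-4,8-bis(acetyloxy)-12-(TBDPSO)-3-formyl-15-iodo-6,10,14-trimethyl-2-methylidenepentadeca-6,10,14-trienoate, via collidinium salt 28 (not isolated)
Conditions: TESOTf (2 equiv), 2,4,6-collidine (3 equiv), CH2Cl2, 0 °C; then H2O; used at once
Reagents that add atoms: water, O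
Why: Silyl triflate/collidine cleavage of a dimethyl acetal (oxocarbenium formation, trapping as the pyridinium salt, hydrolysis) runs under non-acidic, weakly basic conditions that should leave the silyl ether, the allylic acetates and the C1 configuration intact.

Step 17
Reactants: 29 methyl (3S,4S,6E,8S,10E,12S,14E)-4,8-bis(acetyloxy)-12-(TBDPSO)-3-formyl-15-iodo-6,10,14-trimethyl-2-methylidenepentadeca-6,10,14-trienoate
Product: 31 (3aS,4S,6E,8S,10E,12S,14E,15aS)-12-(TBDPSO)-6,10,14-trimethyl-3-methylidene-2-oxo-2,3,3a,4,5,8,9,12,13,15a-decahydrocyclotetradeca[b]furan-4,8-diyl diacetate, via seco hydroxy ester 30 (not isolated)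
Conditions: CrCl2 (10 equiv), NiCl2 (0.1 equiv), DMSO/THF 3:1, rt, syringe-pump addition of 29 to 2 mM; aq. work-up; PPTS (cat.), CH2Cl2, rt
Reagents that add atoms: none
Why: Nozaki–Hiyama–Kishi macrocyclization followed in the same flask by lactonization: zerovalent nickel (from NiCl2 and divalent chromium) inserts into the C3–I bond with retention of the E geometry, and transmetalation gives an alkenylchromium (trivalent) that adds 1,2 to the C2 aldehyde; the closest precedents are alkenyl iodide/aldehyde macrocyclizations of polyoxygenated macrocycles and the one-pot chromium route to α-methylene-γ-butyrolactones. The 14-membered carbocycle closes 14-exo-trig (C3 attacks the exocyclic C2=O), and the butyrolactone then closes 5-exo-trig when the C2 alkoxide, or alcohol 30 under PPTS, attacks the C16 ester carbonyl and expels methanol. The new C2 center is controlled by the C1 center and the C14 acetate: with the ring bond C1–C14 anti to the incoming C3 (the transoid arrangement a 14-membered ring prefers), H outside and C15 inside, Felkin–Anh attack should give the 2S alcohol, which is also the 1,3-anti product relative to the polar C14–OAc group, so both elements reinforce and the lactone is trans-fused. The step needs intra- over intermolecular coupling (slow addition to about 2 mM), reaction of the alkenyl iodide in the presence of two allylic acetates (oxidative addition into C–I is far faster at low NiCl2 loading), and addition to the aldehyde without touching the acrylate or epimerizing C1 (organochromium reagents are non-basic and do not add to esters or enoates). Any minor 2R epimer would give the cis-fused lactone and should be removable by chromatography.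

Step 18
Reactants: 31 (3aS,4S,6E,8S,10E,12S,14E,15aS)-12-(TBDPSO)-6,10,14-trimethyl-3-methylidene-2-oxo-2,3,3a,4,5,8,9,12,13,15a-decahydrocyclotetradeca[b]furan-4,8-diyl diacetate
Product: 32 (3aS,4S,6E,8S,10E,12S,14E,15aS)-12-hydroxy-6,10,14-trimethyl-3-methylidene-2-oxo-2,3,3a,4,5,8,9,12,13,15a-decahydrocyclotetradeca[b]furan-4,8-diyl diacetate (CNP0418981.1)
Conditions: excess HF·pyridine, THF, 0 °C to rt
Reagents that add atoms: none
Why: Fluoride cleavage of the TBDPS ether with HF·pyridine should spare the two acetates and the α-methylene lactone and give the target.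

**Compound list**
1 | methyl acrylate | C=CC(=O)OC | starting material
2 | 2,2-dimethoxyacetaldehyde | O=CC(OC)OC | starting material
3 | methyl 3-hydroxy-4,4-dimethoxy-2-methylidenebutanoate (racemic) | C=C(C(=O)OC)C(O)C(OC)OC | intermediate
4 | methyl (2Z)-2-(bromomethyl)-4,4-dimethoxybut-2-enoate | BrC/C(=C\C(OC)OC)C(=O)OC | intermediate
5 | 4-[(tert-butyldimethylsilyl)oxy]but-1-yne | C#CCCO[Si](C)(C)C(C)(C)C | starting material
6 | dimethyl[(1E)-4-(TBSO)-2-methylbut-1-en-1-yl]alane | C[Al](C)/C=C(\C)CCO[Si](C)(C)C(C)(C)C | intermediate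
7 | lithium butyl(dimethyl)[(1E)-4-(TBSO)-2-methylbut-1-en-1-yl]alanate | [Li+].CCCC[Al-](C)(C)/C=C(\C)CCO[Si](C)(C)C(C)(C)C | intermediate
8 | (2E)-5-(TBSO)-3-methylpent-2-en-1-ol | OC/C=C(\C)CCO[Si](C)(C)C(C)(C)C | intermediate
9 | (2E)-5-(TBSO)-3-methylpent-2-enal | O=C/C=C(\C)CCO[Si](C)(C)C(C)(C)C | intermediate
10 | allenylboronic acid pinacol ester (4,4,5,5-tetramethyl-2-(propa-1,2-dien-1-yl)-1,3,2-dioxaborolane) | C=C=CB1OC(C)(C)C(C)(C)O1 | starting material
11 | O-Bpin boronate ester of 12 | C#CC[C@H](OB1OC(C)(C)C(C)(C)O1)/C=C(\C)CCO[Si](C)(C)C(C)(C)C | intermediate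
12 | (4S,5E)-8-(TBSO)-6-methyloct-5-en-1-yn-4-ol | C#CC[C@H](O)/C=C(\C)CCO[Si](C)(C)C(C)(C)C | intermediate
13 | (4S,5E)-8-(TBSO)-6-methyl-4-(TESO)oct-5-en-1-yne | C#CC[C@H](O[Si](CC)(CC)CC)/C=C(\C)CCO[Si](C)(C)C(C)(C)C | intermediate
14 | dimethyl[(1E,4S,5E)-8-(TBSO)-2,6-dimethyl-4-(TESO)octa-1,5-dien-1-yl]alane | C[Al](C)/C=C(\C)C[C@H](O[Si](CC)(CC)CC)/C=C(\C)CCO[Si](C)(C)C(C)(C)C | intermediate
15 | lithium butyl(dimethyl)[(1E,4S,5E)-8-(TBSO)-2,6-dimethyl-4-(TESO)octa-1,5-dien-1-yl]alanate | [Li+].CCCC[Al-](C)(C)/C=C(\C)C[C@H](O[Si](CC)(CC)CC)/C=C(\C)CCO[Si](C)(C)C(C)(C)C | intermediate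
16 | (2E,5S,6E)-9-(TBSO)-3,7-dimethyl-5-(TESO)nona-2,6-dien-1-ol | OC/C=C(\C)C[C@H](O[Si](CC)(CC)CC)/C=C(\C)CCO[Si](C)(C)C(C)(C)C | intermediate
17 | (2E,5S,6E)-9-(TBSO)-3,7-dimethyl-5-(TESO)nona-2,6-dienal | O=C/C=C(\C)C[C@H](O[Si](CC)(CC)CC)/C=C(\C)CCO[Si](C)(C)C(C)(C)C | intermediate
18 | O-Bpin boronate ester of 19 | C#CC[C@H](OB1OC(C)(C)C(C)(C)O1)/C=C(\C)C[C@H](O[Si](CC)(CC)CC)/C=C(\C)CCO[Si](C)(C)C(C)(C)C | intermediate
19 | (4S,5E,8S,9E)-12-(TBSO)-6,10-dimethyl-8-(TESO)dodeca-5,9-dien-1-yn-4-ol | C#CC[C@H](O)/C=C(\C)C[C@H](O[Si](CC)(CC)CC)/C=C(\C)CCO[Si](C)(C)C(C)(C)C | intermediate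
20 | (4S,5E,8S,9E)-12-(TBSO)-4-(TBDPSO)-6,10-dimethyl-8-(TESO)dodeca-5,9-dien-1-yne | C#CC[C@H](O[Si](c1ccccc1)(c1ccccc1)C(C)(C)C)/C=C(\C)C[C@H](O[Si](CC)(CC)CC)/C=C(\C)CCO[Si](C)(C)C(C)(C)C | intermediate
21 | dimethyl[(1E,4S,5E,8S,9E)-12-(TBSO)-4-(TBDPSO)-2,6,10-trimethyl-8-(TESO)dodeca-1,5,9-trien-1-yl]alane | C[Al](C)/C=C(\C)C[C@H](O[Si](c1ccccc1)(c1ccccc1)C(C)(C)C)/C=C(\C)C[C@H](O[Si](CC)(CC)CC)/C=C(\C)CCO[Si](C)(C)C(C)(C)C | intermediate
22 | (1E,4S,5E,8S,9E)-12-(TBSO)-4-(TBDPSO)-1-iodo-2,6,10-trimethyl-8-(TESO)dodeca-1,5,9-triene | I/C=C(\C)C[C@H](O[Si](c1ccccc1)(c1ccccc1)C(C)(C)C)/C=C(\C)C[C@H](O[Si](CC)(CC)CC)/C=C(\C)CCO[Si](C)(C)C(C)(C)C | intermediate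
23 | (3E,5S,7E,9S,11E)-9-(TBDPSO)-12-iodo-3,7,11-trimethyldodeca-3,7,11-triene-1,5-diol | I/C=C(\C)C[C@H](O[Si](c1ccccc1)(c1ccccc1)C(C)(C)C)/C=C(\C)C[C@H](O)/C=C(\C)CCO | intermediate
24 | (3E,5S,7E,9S,11E)-9-(TBDPSO)-5-hydroxy-12-iodo-3,7,11-trimethyldodeca-3,7,11-trienal | I/C=C(\C)C[C@H](O[Si](c1ccccc1)(c1ccccc1)C(C)(C)C)/C=C(\C)C[C@H](O)/C=C(\C)CC=O | intermediate
25 | 4,8-bis(trimethylsilyl) ether of 26 | I/C=C(\C)C[C@H](O[Si](c1ccccc1)(c1ccccc1)C(C)(C)C)/C=C(\C)C[C@H](O[Si](C)(C)C)/C=C(\C)C[C@H](O[Si](C)(C)C)[C@H](C(=C)C(=O)OC)C(OC)OC | intermediate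
26 | methyl (3S,4S,6E,8S,10E,12S,14E)-12-(TBDPSO)-3-(dimethoxymethyl)-4,8-dihydroxy-15-iodo-6,10,14-trimethyl-2-methylidenepentadeca-6,10,14-trienoate | I/C=C(\C)C[C@H](O[Si](c1ccccc1)(c1ccccc1)C(C)(C)C)/C=C(\C)C[C@H](O)/C=C(\C)C[C@H](O)[C@H](C(=C)C(=O)OC)C(OC)OC | intermediate
27 | methyl (3S,4S,6E,8S,10E,12S,14E)-4,8-bis(acetyloxy)-12-(TBDPSO)-3-(dimethoxymethyl)-15-iodo-6,10,14-trimethyl-2-methylidenepentadeca-6,10,14-trienoate | I/C=C(\C)C[C@H](O[Si](c1ccccc1)(c1ccccc1)C(C)(C)C)/C=C(\C)C[C@H](OC(C)=O)/C=C(\C)C[C@H](OC(C)=O)[C@H](C(=C)C(=O)OC)C(OC)OC | intermediate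
28 | 2,4,6-trimethylpyridinium N,O-acetal triflate from 27 (one OMe replaced by collidinium; epimers at that carbon) | I/C=C(\C)C[C@H](O[Si](c1ccccc1)(c1ccccc1)C(C)(C)C)/C=C(\C)C[C@H](OC(C)=O)/C=C(\C)C[C@H](OC(C)=O)[C@H](C(=C)C(=O)OC)C(OC)[n+]1c(C)cc(C)cc1C.[O-]S(=O)(=O)C(F)(F)F | intermediate
29 | methyl (3S,4S,6E,8S,10E,12S,14E)-4,8-bis(acetyloxy)-12-(TBDPSO)-3-formyl-15-iodo-6,10,14-trimethyl-2-methylidenepentadeca-6,10,14-trienoate | I/C=C(\C)C[C@H](O[Si](c1ccccc1)(c1ccccc1)C(C)(C)C)/C=C(\C)C[C@H](OC(C)=O)/C=C(\C)C[C@H](OC(C)=O)[C@H](C(=C)C(=O)OC)C=O | intermediate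
30 | methyl 2-[(1R,2S,3E,6S,7E,10S,11E,14S)-10,14-bis(acetyloxy)-6-(TBDPSO)-2-hydroxy-4,8,12-trimethylcyclotetradeca-3,7,11-trien-1-yl]prop-2-enoate | O[C@H]1/C=C(\C)C[C@H](O[Si](c2ccccc2)(c2ccccc2)C(C)(C)C)/C=C(\C)C[C@H](OC(C)=O)/C=C(\C)C[C@H](OC(C)=O)[C@@H]1C(=C)C(=O)OC | intermediate
31 | (3aS,4S,6E,8S,10E,12S,14E,15aS)-12-(TBDPSO)-6,10,14-trimethyl-3-methylidene-2-oxo-2,3,3a,4,5,8,9,12,13,15a-decahydrocyclotetradeca[b]furan-4,8-diyl diacetate | C=C1C(=O)O[C@H]2/C=C(\C)C[C@H](O[Si](c3ccccc3)(c3ccccc3)C(C)(C)C)/C=C(\C)C[C@H](OC(C)=O)/C=C(\C)C[C@H](OC(C)=O)[C@H]12 | intermediate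
32 | (3aS,4S,6E,8S,10E,12S,14E,15aS)-12-hydroxy-6,10,14-trimethyl-3-methylidene-2-oxo-2,3,3a,4,5,8,9,12,13,15a-decahydrocyclotetradeca[b]furan-4,8-diyl diacetate (CNP0418981.1) | C=C1C(=O)O[C@H]2/C=C(\C)C[C@H](O)/C=C(\C)C[C@H](OC(C)=O)/C=C(\C)C[C@H](OC(C)=O)[C@H]12 | target

**Step count**
Total steps: 18. Longest linear sequence: 16 (steps 3 to 18, from 5).

**Steps most likely to fail**

Step 17. What may go wrong: addition to the wrong face of the aldehyde, oxidative addition of zerovalent nickel into the allylic acetates, acetyl migration from O14 to the new O2 alkoxide, or intermolecular coupling. Fallback (acetates installed after ring closure, reagent control at C2): setting out from 26, both hydroxyls are silylated (TESOTf, 2,6-lutidine) to the bis(triethylsilyl) ether of 26 F1. Acetal cleavage as in step 16 goes through the collidinium salt F2 to the aldehyde F3. Ring closure with CrCl2/NiCl2 and a stoichiometric chiral oxazoline–sulfonamide ligand (reagent-controlled Nozaki–Hiyama–Kishi reaction) gives the seco hydroxy ester F4 and, after lactonization, the bis(triethylsilyl) macrolactone F5. Buffered HF·pyridine removes only the two TES groups to give the macrolactone diol F6, and acetylation as in step 15 returns to the route at 31.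

Step 14. What may go wrong: low enantio- or diastereoselection with the γ-branched reagent, 1,4-elimination of methoxide from the allylchromium, lactonization of O14 onto C16, or isomerization of aldehyde 24 under amine and silyl chloride. Fallback (boron instead of chromium): setting out from 3, acetylation gives the Baylis–Hillman acetate F7. CuCl-catalysed SN2′ borylation with B2pin2 gives the allylboronate F8, with the acetal carbon cis to CH2B. Allylboration of 24 catalysed by the TRIP acid (closed chair transition state, syn adduct, no base and no silyl chloride) gives the boronate ester F9, which is hydrolysed on work-up and rejoins the route at 26.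

Step 16. What may go wrong: epimerization at C1 or migration of the C15=C17 double bond into conjugation with the new aldehyde during unmasking, or ionization of an allylic acetate by the silyl triflate. Fallback (C2 carried at the alcohol oxidation level and oxidized under neutral conditions): setting out from 1 and commercial (tert-butyldimethylsilyloxy)acetaldehyde, a Morita–Baylis–Hillman reaction gives the silyloxy Baylis–Hillman alcohol F10, and NBS/Me2S gives the silyloxy (2Z)-allyl bromide F11. Chromium allylation of 24 as in step 14 gives, via the bis(trimethylsilyl) ether F12, the silyloxymethyl diol F13. Acetylation gives the silyloxymethyl diacetate F14, buffered HF·pyridine removes the primary TBS ether selectively to the primary alcohol F15, and buffered Dess–Martin oxidation returns to the route at 29.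

Further compounds
F1 | step 17 | bis(triethylsilyl) ether of 26 | I/C=C(\C)C[C@H](O[Si](c1ccccc1)(c1ccccc1)C(C)(C)C)/C=C(\C)C[C@H](O[Si](CC)(CC)CC)/C=C(\C)C[C@H](O[Si](CC)(CC)CC)[C@H](C(=C)C(=O)OC)C(OC)OC
F2 | step 17 | collidinium salt from F1 | I/C=C(\C)C[C@H](O[Si](c1ccccc1)(c1ccccc1)C(C)(C)C)/C=C(\C)C[C@H](O[Si](CC)(CC)CC)/C=C(\C)C[C@H](O[Si](CC)(CC)CC)[C@H](C(=C)C(=O)OC)C(OC)[n+]1c(C)cc(C)cc1C.[O-]S(=O)(=O)C(F)(F)F
F3 | step 17 | aldehyde with O10 and O14 as TES ethers | I/C=C(\C)C[C@H](O[Si](c1ccccc1)(c1ccccc1)C(C)(C)C)/C=C(\C)C[C@H](O[Si](CC)(CC)CC)/C=C(\C)C[C@H](O[Si](CC)(CC)CC)[C@H](C(=C)C(=O)OC)C=O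
F4 | step 17 | seco hydroxy ester with O10 and O14 as TES ethers | O[C@H]1/C=C(\C)C[C@H](O[Si](c2ccccc2)(c2ccccc2)C(C)(C)C)/C=C(\C)C[C@H](O[Si](CC)(CC)CC)/C=C(\C)C[C@H](O[Si](CC)(CC)CC)[C@@H]1C(=C)C(=O)OC
F5 | step 17 | bis(triethylsilyl) macrolactone | C=C1C(=O)O[C@H]2/C=C(\C)C[C@H](O[Si](c3ccccc3)(c3ccccc3)C(C)(C)C)/C=C(\C)C[C@H](O[Si](CC)(CC)CC)/C=C(\C)C[C@H](O[Si](CC)(CC)CC)[C@H]12
F6 | step 17 | macrolactone diol (O10, O14 free; O6 as TBDPS ether) | C=C1C(=O)O[C@H]2/C=C(\C)C[C@H](O[Si](c3ccccc3)(c3ccccc3)C(C)(C)C)/C=C(\C)C[C@H](O)/C=C(\C)C[C@H](O)[C@H]12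
F7 | step 14 | methyl 3-(acetyloxy)-4,4-dimethoxy-2-methylidenebutanoate | C=C(C(=O)OC)C(OC(C)=O)C(OC)OC
F8 | step 14 | methyl (2E)-4,4-dimethoxy-2-[(4,4,5,5-tetramethyl-1,3,2-dioxaborolan-2-yl)methyl]but-2-enoate | COC(=O)/C(CB1OC(C)(C)C(C)(C)O1)=C/C(OC)OC
F9 | step 14 | O14-Bpin boronate ester of 26 | I/C=C(\C)C[C@H](O[Si](c1ccccc1)(c1ccccc1)C(C)(C)C)/C=C(\C)C[C@H](O)/C=C(\C)C[C@H](OB1OC(C)(C)C(C)(C)O1)[C@H](C(=C)C(=O)OC)C(OC)OC
F10 | step 16 | methyl 4-(TBSO)-3-hydroxy-2-methylidenebutanoate | C=C(C(=O)OC)C(O)CO[Si](C)(C)C(C)(C)C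
F11 | step 16 | methyl (2Z)-2-(bromomethyl)-4-(TBSO)but-2-enoate | BrC/C(=C\CO[Si](C)(C)C(C)(C)C)C(=O)OC
F12 | step 16 | bis(trimethylsilyl) ether of F13 | I/C=C(\C)C[C@H](O[Si](c1ccccc1)(c1ccccc1)C(C)(C)C)/C=C(\C)C[C@H](O[Si](C)(C)C)/C=C(\C)C[C@H](O[Si](C)(C)C)[C@H](C(=C)C(=O)OC)CO[Si](C)(C)C(C)(C)C
F13 | step 16 | analogue of 26 with CH2OTBS in place of CH(OMe)2 | I/C=C(\C)C[C@H](O[Si](c1ccccc1)(c1ccccc1)C(C)(C)C)/C=C(\C)C[C@H](O)/C=C(\C)C[C@H](O)[C@H](C(=C)C(=O)OC)CO[Si](C)(C)C(C)(C)C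
F14 | step 16 | analogue of 27 with CH2OTBS in place of CH(OMe)2 | I/C=C(\C)C[C@H](O[Si](c1ccccc1)(c1ccccc1)C(C)(C)C)/C=C(\C)C[C@H](OC(C)=O)/C=C(\C)C[C@H](OC(C)=O)[C@H](C(=C)C(=O)OC)CO[Si](C)(C)C(C)(C)C
F15 | step 16 | primary alcohol (CH2OH at C2) corresponding to 29 | I/C=C(\C)C[C@H](O[Si](c1ccccc1)(c1ccccc1)C(C)(C)C)/C=C(\C)C[C@H](OC(C)=O)/C=C(\C)C[C@H](OC(C)=O)[C@H](C(=C)C(=O)OC)CO
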